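- Retrosynthesis: the C1 acid is carried as a methyl ester; the ring is opened at C8–C12 to an acyclic (10S)-10-pivaloyloxy-11,13-dien-8-yne, which is cut at C9–C10 (alkyne plus dienal), and the dienal at C11=C12 (Wittig) and C13=C14 (cross-metathesis).
- Enabling feature: ring carbons C8–C12 with oxygen on C9 (C8 sp3, C9=O, C10=C11, C12 sp3) form a 2-oxypentadienyl unit. As in the allene oxide pathway to cyclopentenone oxylipins, such a cation closes between its two ends; here it is generated from a C8≡C9 alkyne, a C10 acyloxy carbinol and an E C11=C12 alkene under gold catalysis.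
- Forward order: (S)-oct-1-en-3-ol → acetate → enal → dienal (C10–C20); union with methyl non-8-ynoate (C1–C9) at C9–C10; pivalate; ring closure C8–C12; ester hydrolysis.
- Stereochemistry: C15 comes from the commercial alcohol; C10 (temporary) from ligand-controlled alkynylation; C12 from C10 by chirality transfer in the ring closure; C8 by thermodynamic control (trans); both E alkenes from metathesis and Wittig.
- The C10 pivalate is the only helper group: it migrates to C9, delivers the ketone oxygen and leaves as pivalic acid in the same step.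

Key step: step 7

Remark: prostanoid numbering (carboxyl carbon C1 to C20) is used for chain positions. The (R,R) antipode of ProPhenol is assumed to deliver the alkynyl group to the Re face of the dienal (giving 10S), and (10S) is assumed to transfer to (12S) by the anti relation argued in step 7. If a trial run shows the reverse sense in either case, the other ligand antipode is used.

**Route**

Step 1
Reactants: 1 (S)-oct-1-en-3-ol
Product: 2 (S)-oct-1-en-3-yl acetate
Conditions: Ac2O, Et3N, DMAP (cat.), CH2Cl2, 0 °C to 23 °C
Reagents that add atoms: acetic anhydride CC(=O)OC(C)=O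
Why: DMAP-catalysed acylation of the secondary allylic alcohol installs the acetate of the target at the outset without touching the C15 stereocentre, which is bought in.

Step 2
Reactants: 2 (S)-oct-1-en-3-yl acetate
Product: 3 (2E,4S)-4-acetoxynon-2-enal
Conditions: crotonaldehyde (5 equiv), second-generation Hoveyda–Grubbs catalyst (3 mol %), CH2Cl2, 40 °C
Reagents that add atoms: crotonaldehyde C/C=C/C=O
Why: Olefin cross-metathesis of the terminal alkene with an excess of the electron-poor partner should give the E enal under thermodynamic control, with the allylic C–O centre untouched.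

Step 3
Reactants: 3 (2E,4S)-4-acetoxynon-2-enal
Product: 4 (2E,4E,6S)-6-acetoxyundeca-2,4-dienal
Conditions: Ph3P=CHCHO (1.05 equiv), toluene, 80 °C
Reagents that add atoms: (triphenylphosphoranylidene)acetaldehyde O=CC=P(c1ccccc1)(c1ccccc1)c1ccccc1
Why: Wittig olefination with the stabilised formylmethylene ylide is E-selective and adds C10 and C11; about one equivalent is used because the product dienal is the less electrophilic aldehyde.

Step 4
Reactants: 5 non-8-ynoic acid
Product: 6 methyl non-8-ynoate
Conditions: MeOH, H2SO4 (cat.), reflux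
Reagents that add atoms: methanol CO
Why: Fischer esterification masks the acid as the ester that the enzymatic last step removes at neutral pH; the terminal alkyne is inert.

Step 5
Reactants: 4 (2E,4E,6S)-6-acetoxyundeca-2,4-dienal; 6 methyl non-8-ynoate
Product: 8 methyl (10S,11E,13E,15S)-15-acetoxy-10-hydroxyicosa-11,13-dien-8-ynoate, via methylzinc acetylide 7 (not isolated)
Conditions: 6 (3 equiv), Me2Zn (3 equiv), (R,R)-ProPhenol (20 mol %), Ph3P=O (40 mol %), toluene, 23 °C; then 4, 4 °C; aq. NH4Cl
Reagents that add atoms: none
Why: Catalytic enantioselective alkynylation of an aldehyde by an alkynylzinc, with the catalyst formed in the flask from Me2Zn and ProPhenol and known to suit α,β-unsaturated aldehydes, should add to the Re face and set C10 as S under ligand control, while the dialkylzinc leaves both esters alone.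

Step 6
Reactants: 8 methyl (10S,11E,13E,15S)-15-acetoxy-10-hydroxyicosa-11,13-dien-8-ynoate
Product: 9 methyl (10S,11E,13E,15S)-15-acetoxy-10-(pivaloyloxy)icosa-11,13-dien-8-ynoate
Conditions: PivCl, Et3N, DMAP (cat.), CH2Cl2, 0 °C; chromatography on Et3N-buffered silica
Reagents that add atoms: pivaloyl chloride CC(C)(C)C(Cl)=O
Why: O-acylation installs the migrating group with retention at C10, since the C–O bond is not broken; the hindered, poorly ionising pivalate is chosen for configurational stability.

Step 7
Reactants: 9 methyl (10S,11E,13E,15S)-15-acetoxy-10-(pivaloyloxy)icosa-11,13-dien-8-ynoate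
Product: 12 methyl 7-[(1R,2S)-2-[(1E,3S)-3-acetoxyoct-1-enyl]-5-oxocyclopent-3-enyl]heptanoate, via cyclopentadienyl pivalate 10 (not isolated), via 8-epi enone 11 (not isolated)
Conditions: Ph3PAuNTf2 (5 mol %), MeCN containing H2O (2 equiv), −20 °C; then Et3N (0.2 equiv), CH2Cl2, 0 °C
Reagents that add atoms: none
Why: Monovalent gold binds the C8≡C9 alkyne, the pivalate carbonyl oxygen adds to C9 anti to the metal and the acyloxy group shifts from C10 to C9, which turns C8–C9(OPiv)–C10–C11–C12 into a vinylgold/2-acyloxypentadienyl cation that closes the C8–C12 bond and, after loss of the metal and hydrolysis of dienyl pivalate 10 by the water present, gives the enone. The closest known reaction type is the gold-catalysed Rautenstrauch rearrangement of 1-alkynylallyl pivalates (3-acyloxy-1,4-enynes), and the cation is the acylated counterpart of the oxidopentadienyl cation that closes the same bond in the allene oxide pathway to cyclopentenone oxylipins. The cyclopentene ring C8–C12 is closed by a 4π conrotatory electrocyclisation, equivalent to a 5-endo-trig anti-SN2' attack of the vinylgold carbon C8 on C12. C12 is controlled by C10: the new bond should form on the face of the E alkene opposite to the departing C10–O bond before the cation can flatten, so that (10S) should give (12S); C8 is set by protonation and then by equilibration with Et3N, which should place the α-chain trans to the C12 substituent (8R). The step needs 1,2- over 1,3-acyloxy shift, closure at C12 and not at C14, and no ionisation of the C10 ester: the E geometry of C11=C12 keeps C14 out of reach of C8 (a seven-membered ring would hold a trans alkene), the low temperature and the poorly ionising pivalate favour the concerted path, and the C15 acetate is an ordinary allylic ester once C12 is tetrahedral.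

Step 8
Reactants: 12 methyl 7-[(1R,2S)-2-[(1E,3S)-3-acetoxyoct-1-enyl]-5-oxocyclopent-3-enyl]heptanoate
Product: 13 7-[(1R,2S)-2-[(1E,3S)-3-acetoxyoct-1-enyl]-5-oxocyclopent-3-enyl]heptanoic acid
Conditions: Novozym 435 (immobilised Candida antarctica lipase B), phosphate buffer pH 7, acetone, 30 °C
Reagents that add atoms: water O
Why: Lipase-catalysed ester hydrolysis at neutral pH should take the unhindered methyl ester of the long-chain acid and leave the C15 acetate, whose secondary carbinol carries two large groups that the narrow alcohol pocket of this lipase should reject, while the base-sensitive 4,5-disubstituted cyclopentenone is not exposed to hydroxide.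

**Compound list**

1 | (S)-oct-1-en-3-ol | C=C[C@@H](O)CCCCC | starting material
2 | (S)-oct-1-en-3-yl acetate | C=C[C@@H](OC(C)=O)CCCCC | intermediate
3 | (2E,4S)-4-acetoxynon-2-enal | O=C/C=C/[C@@H](OC(C)=O)CCCCC | intermediate
4 | (2E,4E,6S)-6-acetoxyundeca-2,4-dienal | O=C/C=C/C=C/[C@@H](OC(C)=O)CCCCC | intermediate
5 | non-8-ynoic acid | C#CCCCCCCC(=O)O | starting material
6 | methyl non-8-ynoate | C#CCCCCCCC(=O)OC | intermediate
7 | methyl 9-(methylzincio)non-8-ynoate (methylzinc acetylide of 6) | C[Zn]C#CCCCCCCC(=O)OC | intermediate
8 | methyl (10S,11E,13E,15S)-15-acetoxy-10-hydroxyicosa-11,13-dien-8-ynoate | COC(=O)CCCCCCC#C[C@@H](O)/C=C/C=C/[C@@H](OC(C)=O)CCCCC | intermediate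
9 | methyl (10S,11E,13E,15S)-15-acetoxy-10-(pivaloyloxy)icosa-11,13-dien-8-ynoate | COC(=O)CCCCCCC#C[C@@H](OC(=O)C(C)(C)C)/C=C/C=C/[C@@H](OC(C)=O)CCCCC | intermediate
10 | methyl 7-[(5S)-5-[(1E,3S)-3-acetoxyoct-1-enyl]-2-(pivaloyloxy)cyclopenta-1,3-dienyl]heptanoate | COC(=O)CCCCCCC1=C(OC(=O)C(C)(C)C)C=C[C@@H]1/C=C/[C@@H](OC(C)=O)CCCCC | intermediate
11 | methyl 7-[(1S,2S)-2-[(1E,3S)-3-acetoxyoct-1-enyl]-5-oxocyclopent-3-enyl]heptanoate (8-epimer of 12, chains cis) | CCCCC[C@@H](/C=C/[C@H]1C=CC(=O)[C@H]1CCCCCCC(=O)OC)OC(C)=O | intermediate
12 | methyl 7-[(1R,2S)-2-[(1E,3S)-3-acetoxyoct-1-enyl]-5-oxocyclopent-3-enyl]heptanoate | CCCCC[C@@H](/C=C/[C@H]1C=CC(=O)[C@@H]1CCCCCCC(=O)OC)OC(C)=O | intermediate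
13 | 7-[(1R,2S)-2-[(1E,3S)-3-acetoxyoct-1-enyl]-5-oxocyclopent-3-enyl]heptanoic acid | CCCCC[C@@H](/C=C/[C@H]1C=CC(=O)[C@@H]1CCCCCCC(=O)O)OC(C)=O | target

**Count and risks**

Total steps: 8. Longest linear sequence: 7 (steps 1, 2, 3, 5, 6, 7, 8).

Step 7. What may go wrong: ionisation of the doubly activated C10 pivalate, or a 1,3-acyloxy shift to an allenyl ester (a known competing path for internal alkynes) under the cationic catalyst. Either would erode the transfer of configuration from C10 to C12 or divert the closure; the conjugated C13=C14 bond may also interfere. Fallback, setting out from 3 and coming back at 12: the C13=C14 bond is masked during ring closure, so that the C10 ester is only singly allylic. Benzeneselenol (cat. Et3N, CH2Cl2, 0 °C) is added to enal 3 to give (4S)-4-acetoxy-3-(phenylselanyl)nonanal F1 as a mixture of C3 epimers, which is of no consequence. Wittig homologation as in step 3 then gives (2E,6S)-6-acetoxy-5-(phenylselanyl)undec-2-enal F2. Alkynylation with 6 as in step 5 gives methyl (10S,11E,15S)-15-acetoxy-10-hydroxy-14-(phenylselanyl)icos-11-en-8-ynoate F3, and pivaloylation as in step 6 gives methyl (10S,11E,15S)-15-acetoxy-14-(phenylselanyl)-10-(pivaloyloxy)icos-11-en-8-ynoate F4. The gold-catalysed rearrangement, now on an isolated E alkene and run with a higher loading of Ph3PAuNTf2 (10 mol %) to offset binding of the selenide to gold, followed by amine equilibration, should give methyl 7-[(1R,2S)-2-[(3S)-3-acetoxy-2-(phenylselanyl)octyl]-5-oxocyclopent-3-enyl]heptanoate F5. H2O2 and pyridine in CH2Cl2 at 0 °C oxidise selenium; the selenoxide should eliminate syn, away from the acetoxy-bearing carbon, and restore the (13E) allylic acetate of 12.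

Step 5. What may go wrong: slow addition to the deactivated dienal and poor or reversed facial selectivity at C10. Fallback, setting out from 4 and 6 and coming back at 8: the configuration is set by reduction instead of addition. Zinc acetylide 7 is added to 4 without chiral ligand (Me2Zn, N-methylimidazole, toluene, 23 °C) to give methyl (11E,13E,15S)-15-acetoxy-10-hydroxyicosa-11,13-dien-8-ynoate F6 as a mixture of C10 epimers. MnO2 in CH2Cl2 oxidises it to methyl (11E,13E,15S)-15-acetoxy-10-oxoicosa-11,13-dien-8-ynoate F7. Midland reduction with (S)-Alpine-Borane (THF, 23 °C), in which the alkynyl arm acts as the small group, should return the (10S) alcohol 8.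

Step 8. What may go wrong: competing loss of the C15 acetate, or sluggish hydrolysis of the methyl ester. Fallback, setting out from 12 and coming back at 13: selectivity is given up and the acetate is put back. Porcine liver esterase (phosphate buffer pH 7.5, 30 °C) cleaves both esters to 7-[(1R,2S)-2-[(1E,3S)-3-hydroxyoct-1-enyl]-5-oxocyclopent-3-enyl]heptanoic acid F8, the 15-hydroxy acid. Ac2O and pyridine at 0 °C, followed by aqueous work-up to hydrolyse the mixed anhydride, acetylate the C15 hydroxyl and give 13.

**Further compounds**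

F1 | step 7 | (4S)-4-acetoxy-3-(phenylselanyl)nonanal | O=CCC([Se]c1ccccc1)[C@@H](OC(C)=O)CCCCC
F2 | step 7 | (2E,6S)-6-acetoxy-5-(phenylselanyl)undec-2-enal | O=C/C=C/CC([Se]c1ccccc1)[C@@H](OC(C)=O)CCCCC
F3 | step 7 | methyl (10S,11E,15S)-15-acetoxy-10-hydroxy-14-(phenylselanyl)icos-11-en-8-ynoate | COC(=O)CCCCCCC#C[C@@H](O)/C=C/CC([Se]c1ccccc1)[C@@H](OC(C)=O)CCCCC
F4 | step 7 | methyl (10S,11E,15S)-15-acetoxy-14-(phenylselanyl)-10-(pivaloyloxy)icos-11-en-8-ynoate | COC(=O)CCCCCCC#C[C@@H](OC(=O)C(C)(C)C)/C=C/CC([Se]c1ccccc1)[C@@H](OC(C)=O)CCCCC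
F5 | step 7 | methyl 7-[(1R,2S)-2-[(3S)-3-acetoxy-2-(phenylselanyl)octyl]-5-oxocyclopent-3-enyl]heptanoate | CCCCC[C@H](OC(C)=O)C([Se]c1ccccc1)C[C@H]1C=CC(=O)[C@@H]1CCCCCCC(=O)OC
F6 | step 5 | methyl (11E,13E,15S)-15-acetoxy-10-hydroxyicosa-11,13-dien-8-ynoate (C10 epimer mixture) | COC(=O)CCCCCCC#CC(O)/C=C/C=C/[C@@H](OC(C)=O)CCCCC
F7 | step 5 | methyl (11E,13E,15S)-15-acetoxy-10-oxoicosa-11,13-dien-8-ynoate | COC(=O)CCCCCCC#CC(=O)/C=C/C=C/[C@@H](OC(C)=O)CCCCC
F8 | step 8 | 7-[(1R,2S)-2-[(1E,3S)-3-hydroxyoct-1-enyl]-5-oxocyclopent-3-enyl]heptanoic acid | CCCCC[C@H](O)/C=C/[C@H]1C=CC(=O)[C@@H]1CCCCCCC(=O)O
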